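## Retrosynthetic overview

1. The chalcone C=C is cut by a Claisen–Schmidt disconnection into a 3-prenylresacetophenone (ring A) and a dihydrobenzofuran-5-carbaldehyde (ring B part); the aldehyde carbon comes from CO on an aryl bromide.
2. The trans-3-hydroxy-2-(2-hydroxypropan-2-yl)dihydrobenzofuran comes from 6-bromo-2,2-dimethyl-2H-chromene by an enantioselective ring contraction triggered by trivalent iodine: a 1,2-shift of the aryloxy oxygen from CMe2 to C3 (pyran to furan) that sets both stereocentres.
3. The chromene comes from 4-bromophenol and 3-methylbut-2-enal; the ring A ketone comes from resorcinol, acetic acid and prenyl bromide.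
4. Ring order: the pyran ring is made first and then contracted to the dihydrofuran ring; both benzene rings are bought.

Assumption: the sense of induction of the lactate-derived λ3-iodane in step 2 is assigned by analogy with its diacetoxylation of styrenes. If the opposite sense is found, the (R,R)-reagent from the other lactate enantiomer is used, with nothing else changed.

## Route

Step 1
Reactants: 1 4-bromophenol; 2 3-methylbut-2-enal
Product: 3 6-bromo-2,2-dimethyl-2H-chromene
Conditions: PhB(OH)2 (1.0 equiv), AcOH, toluene, reflux (Dean–Stark), 24 h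
Reagents that add atoms: none
Why: Phenylboronic acid condenses with the phenol and the enal to a 1,3,2-benzodioxaborin that fragments to an ortho-quinone methide, which closes by oxa-6π electrocyclisation to the 2H-chromene (boronic acid-templated chromene annulation); the para bromine leaves only the ortho positions open and no stereocentre is formed.

Step 2
Reactants: 3 6-bromo-2,2-dimethyl-2H-chromene
Product: 6 (2R,3R)-5-bromo-2-(2-hydroxypropan-2-yl)-2,3-dihydro-1-benzofuran-3-ol, via trans-iodane adduct 4 (not isolated), via hydroxy acetate 5 (not isolated)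
Conditions: (S,S)-lactate aryl-λ3-iodane diacetate (1.2 equiv), TfOH (20 mol%), CH2Cl2, −78 → −40 °C; then H2O/THF, −40 °C → rt; then NaOH, MeOH/H2O, 40 °C
Reagents that add atoms: dimethyl (2S,2'S)-2,2'-{[2-(diacetoxy-λ3-iodanyl)-1,3-phenylene]bis(oxy)}dipropanoate (acetoxy oxygen at the benzylic carbon), COC(=O)[C@H](C)Oc1cccc(O[C@@H](C)C(=O)OC)c1I(OC(C)=O)OC(C)=O; water (oxygen of the tertiary alcohol), O
Why: Proposed new method: the chiral aryl-λ3-iodane adds face-selectively to the styrene-type C3=C4 bond, iodine at C3 and acetate anti at benzylic C4, giving the trans-(3S,4R) adduct 4; the bulky iodanyl group sits equatorial, which puts the C2–O1 bond antiperiplanar to C3–I, so loss of the aryl iodide is assisted by a 1,2-shift of the aryloxy oxygen from C2 to C3 with inversion at C3 (this becomes furan C2, R) while the C4 acetate centre is retained (furan C3, R, hence trans), and the gem-dimethyl carbon, now a tertiary cation/oxiranium, is trapped by the neighbouring acetate and water as the tertiary alcohol before saponification; the closest known reaction types are the enantioselective Prévost/Woodward diacetoxylation of styrenes with chiral trivalent-iodine reagents and the sulfonate-triggered ring contraction of 2,2-dimethylchroman-3-ols (and of pyranoside 2-triflates) by ring-oxygen shift.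

Step 3
Reactants: 6 (2R,3R)-5-bromo-2-(2-hydroxypropan-2-yl)-2,3-dihydro-1-benzofuran-3-ol
Product: 7 (2R,3R)-3-hydroxy-2-(2-hydroxypropan-2-yl)-2,3-dihydro-1-benzofuran-5-carbaldehyde
Conditions: Pd(OAc)2 (1 mol%), di(1-adamantyl)-n-butylphosphine (3 mol%), TMEDA (1.0 equiv), CO/H2 (1:1, 5 bar), toluene, 100 °C
Reagents that add atoms: carbon monoxide, [C-]#[O+]
Why: Palladium-catalysed reductive carbonylation of an aryl bromide (oxidative addition to zerovalent palladium, CO insertion, hydrogenolysis of the acyl–palladium bond) tolerates free alcohols and does not touch either stereocentre.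

Step 4
Reactants: 8 resorcinol
Product: 9 1-(2,4-dihydroxyphenyl)ethan-1-one
Conditions: AcOH, ZnCl2, 140 °C
Reagents that add atoms: acetic acid, CC(=O)O
Why: Nencki reaction (ZnCl2-mediated Friedel–Crafts C-acylation, partly via the O-acetate and Fries shift) at C4 of resorcinol, ortho to one hydroxyl and para to the other; no stereocentre is formed.

Step 5
Reactants: 9 1-(2,4-dihydroxyphenyl)ethan-1-one; 10 1-bromo-3-methylbut-2-ene (prenyl bromide)
Product: 11 1-[2,4-dihydroxy-3-(3-methylbut-2-en-1-yl)phenyl]ethan-1-one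
Conditions: KOH (10% aq), 0 °C → rt, 12 h; chromatography
Reagents that add atoms: none
Why: C-alkylation of the ambident resorcinolate dianion in water, where hydrogen bonding shields the oxygens, occurs by SN2 at the primary allylic carbon and preferentially at C3, the carbon flanked by both oxygens; the 5-prenyl and bis-prenyl by-products are separated and no stereocentre is formed.

Step 6
Reactants: 11 1-[2,4-dihydroxy-3-(3-methylbut-2-en-1-yl)phenyl]ethan-1-one; 7 (2R,3R)-3-hydroxy-2-(2-hydroxypropan-2-yl)-2,3-dihydro-1-benzofuran-5-carbaldehyde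
Product: 12 Paratocarpin G, (E)-1-[2,4-dihydroxy-3-(3-methylbut-2-en-1-yl)phenyl]-3-[(2R,3R)-3-hydroxy-2-(2-hydroxypropan-2-yl)-2,3-dihydro-1-benzofuran-5-yl]prop-2-en-1-one
Conditions: KOH (50% aq, 10 equiv), EtOH, rt, 48 h; then 1 M HCl, 0 °C, to pH 5
Reagents that add atoms: none
Why: Claisen–Schmidt condensation (aldol addition of the methyl ketone enolate to the non-enolisable aldehyde, then E1cB dehydration) gives the conjugated (E)-enone under thermodynamic control; the two stereocentres of 7 carry no acidic hydrogen and are not epimerised, and the phenoxide form keeps the chalcone from closing to the flavanone.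

## Compound list

1 | 4-bromophenol | Oc1ccc(Br)cc1 | starting material
2 | 3-methylbut-2-enal | CC(C)=CC=O | starting material
3 | 6-bromo-2,2-dimethyl-2H-chromene | CC1(C)C=Cc2cc(Br)ccc2O1 | intermediate
4 | (3S,4R)-4-acetoxy-3-[acetoxy(aryl)-λ3-iodanyl]-6-bromo-2,2-dimethylchromane, aryl = 2,6-bis[(S)-1-methoxy-1-oxopropan-2-yloxy]phenyl, iodine and 4-acetoxy trans | CC1(C)Oc2ccc(Br)cc2[C@@H](OC(C)=O)[C@@H]1I(OC(C)=O)c1c(O[C@@H](C)C(=O)OC)cccc1O[C@@H](C)C(=O)OC | intermediate
5 | (2R,3R)-5-bromo-2-(2-hydroxypropan-2-yl)-2,3-dihydro-1-benzofuran-3-yl acetate (any regioisomeric acetate or diacetate converges on saponification) | Brc1ccc2c(c1)[C@@H](OC(C)=O)[C@H](C(C)(C)O)O2 | intermediate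
6 | (2R,3R)-5-bromo-2-(2-hydroxypropan-2-yl)-2,3-dihydro-1-benzofuran-3-ol (2,3-trans) | Brc1ccc2c(c1)[C@@H](O)[C@H](C(C)(C)O)O2 | intermediate
7 | (2R,3R)-3-hydroxy-2-(2-hydroxypropan-2-yl)-2,3-dihydro-1-benzofuran-5-carbaldehyde | O=Cc1ccc2c(c1)[C@@H](O)[C@H](C(C)(C)O)O2 | intermediate
8 | resorcinol | Oc1cccc(O)c1 | starting material
9 | 1-(2,4-dihydroxyphenyl)ethan-1-one | CC(=O)c1ccc(O)cc1O | intermediate
10 | 1-bromo-3-methylbut-2-ene | CC(C)=CCBr | starting material
11 | 1-[2,4-dihydroxy-3-(3-methylbut-2-en-1-yl)phenyl]ethan-1-one | CC(=O)c1ccc(O)c(CC=C(C)C)c1O | intermediate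
12 | Paratocarpin G | CC(C)=CCc1c(O)ccc(C(=O)/C=C/c2ccc3c(c2)[C@@H](O)[C@H](C(C)(C)O)O3)c1O | target

## Step count and risks

Total step count: 6. Longest linear sequence: 4 (steps 1, 2, 3, 6).

Three steps most likely to fail:

**Step 2 (the proposed new method).** The C4–C4a aryl bond is also antiperiplanar to C3–I in the diequatorial conformer, and its migration would give a 3-formyl-2,2-dimethyldihydrobenzofuran acylal. From the diaxial conformer, acetoxy participation (Prévost/Woodward diacetates) or a methyl shift can compete. The enantioselectivity may also fall short; diol 6 is expected to be crystalline and can be recrystallised to raise the ee. The fallback uses known reaction types and sets out from 3. Jacobsen–Katsuki epoxidation with NaOCl, 4-phenylpyridine N-oxide and (S,S)-N,N'-bis(3,5-di-tert-butylsalicylidene)-1,2-cyclohexanediaminomanganese chloride in CH2Cl2 at 0 °C gives (3S,4S)-6-bromo-3,4-epoxy-2,2-dimethylchromane F1. Opening at the benzylic carbon with CsOAc/AcOH in DMF at 60 °C, with inversion, gives (3S,4R)-6-bromo-3-hydroxy-2,2-dimethylchroman-4-yl acetate F2. Tf2O and 2,6-lutidine in CH2Cl2 at −78 °C give (3S,4R)-4-acetoxy-6-bromo-2,2-dimethylchroman-3-yl trifluoromethanesulfonate F3. On warming with aqueous THF, F3 undergoes the established sulfonate-triggered 1,2-aryloxy shift with capture by water and comes back to the route at 5, which is saponified to 6 as in step 2.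

**Step 5.** Direct C-prenylation is short but gives a modest yield, with 5-prenyl, bis-prenyl and O-prenyl by-products. The fallback sets out from 9. Alkylation of the 4-hydroxyl with 3-chloro-3-methylbut-1-yne (K2CO3, KI, CuI, acetone, reflux) gives 1-[2-hydroxy-4-(2-methylbut-3-yn-2-yloxy)phenyl]ethan-1-one F4. Semi-hydrogenation (H2, Pd/CaCO3 poisoned with Pb(OAc)2, quinoline, EtOAc) gives 1-[2-hydroxy-4-(2-methylbut-3-en-2-yloxy)phenyl]ethan-1-one F5. Aromatic Claisen rearrangement of F5 in N,N-diethylaniline at 130 °C transfers the allyl unit with inversion to C3, the position favoured in chelated 2-hydroxyacetophenones, and comes back to the route at 11.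

**Step 6.** The unprotected 4'-phenoxide slows enolate formation, and flavanone closure or incomplete conversion can lower the yield. The fallback sets out from 11. Selective allylation of the non-chelated 4-hydroxyl (allyl bromide, K2CO3, acetone) gives 1-[2-hydroxy-3-(3-methylbut-2-en-1-yl)-4-(prop-2-en-1-yloxy)phenyl]ethan-1-one F6. Claisen–Schmidt condensation of F6 with 7 (KOH, EtOH, rt) gives (E)-1-[2-hydroxy-3-(3-methylbut-2-en-1-yl)-4-(prop-2-en-1-yloxy)phenyl]-3-[(2R,3R)-3-hydroxy-2-(2-hydroxypropan-2-yl)-2,3-dihydro-1-benzofuran-5-yl]prop-2-en-1-one F7. Deallylation of F7 with Pd(PPh3)4 (cat.), K2CO3, MeOH at rt comes back to the route at 12, with no acid used.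

## Further compounds

F1 | step 2 | (3S,4S)-6-bromo-3,4-epoxy-2,2-dimethylchromane | CC1(C)Oc2ccc(Br)cc2[C@@H]2O[C@H]12
F2 | step 2 | (3S,4R)-6-bromo-3-hydroxy-2,2-dimethylchroman-4-yl acetate | CC1(C)Oc2ccc(Br)cc2[C@@H](OC(C)=O)[C@@H]1O
F3 | step 2 | (3S,4R)-4-acetoxy-6-bromo-2,2-dimethylchroman-3-yl trifluoromethanesulfonate | CC1(C)Oc2ccc(Br)cc2[C@@H](OC(C)=O)[C@@H]1OS(=O)(=O)C(F)(F)F
F4 | step 5 | 1-[2-hydroxy-4-(2-methylbut-3-yn-2-yloxy)phenyl]ethan-1-one | CC(=O)c1ccc(OC(C)(C)C#C)cc1O
F5 | step 5 | 1-[2-hydroxy-4-(2-methylbut-3-en-2-yloxy)phenyl]ethan-1-one | CC(=O)c1ccc(OC(C)(C)C=C)cc1O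
F6 | step 6 | 1-[2-hydroxy-3-(3-methylbut-2-en-1-yl)-4-(prop-2-en-1-yloxy)phenyl]ethan-1-one | CC(=O)c1ccc(OCC=C)c(CC=C(C)C)c1O
F7 | step 6 | (E)-1-[2-hydroxy-3-(3-methylbut-2-en-1-yl)-4-(prop-2-en-1-yloxy)phenyl]-3-[(2R,3R)-3-hydroxy-2-(2-hydroxypropan-2-yl)-2,3-dihydro-1-benzofuran-5-yl]prop-2-en-1-one | CC(C)=CCc1c(OCC=C)ccc(C(=O)/C=C/c2ccc3c(c2)[C@@H](O)[C@H](C(C)(C)O)O3)c1O
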